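Meridianin F is cut through the benzene ring of the indole. C5 and C6, the neighbouring bromine-bearing carbons, are a symmetry-related pair that maps onto bis(trimethylsilyl)acetylene, and each C–Si bond is later exchanged for C–Br at the same carbon. One cobalt-mediated [2+2+2] cotrimerization forms C3a–C7a, C4–C5 and C6–C7. It closes the benzene ring and the five-membered nitrogen ring together as a 5,6-disilylindoline. The precursor is an N-tosyl ynamide 1,6-diyne. Its propargylic carbon (future C3) carries the di-Boc-aminopyrimidine and a silyloxy group, which blocks allene formation and later leaves as water to give the indole.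

Key step: step 7

Remark on the precursor design: a diyne with hydrogen at the propargylic carbon was set aside.
- A C–H flanked by an alkyne and a 4-pyrimidinyl ring would drift to the allene in every basic operation.
- Its α-pyrimidinyl β-sulfonamido aldehyde forerunner would lose sulfonamide by E1cB.
- An electron-poor N-sulfonylindoline resists quinone dehydrogenation.

A triethylsilyloxy group at this carbon leaves the carbon–nitrogen skeleton and the disconnection unchanged. It is a spectator in the cyclotrimerization and already carries the indole oxidation level.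

Remark on stereochemistry: every intermediate that contains the quaternary carbinol carbon (future C3) is a racemate, so its SMILES carries no descriptor. This centre becomes sp2 in step 10 and the target is achiral.

Step 1
Reactants: 1 2-amino-4-chloropyrimidine
Product: 2 di-tert-butyl (4-chloropyrimidin-2-yl)imidodicarbonate
Conditions: Boc2O (2.5 equiv), DMAP (10 mol %), THF, rt
Reagents that add atoms: di-tert-butyl dicarbonate, CC(C)(C)OC(=O)OC(=O)OC(C)(C)C
Why: DMAP-catalysed exhaustive N-acylation (Boc protection) of a heteroarylamine is routine, removes both N–H bonds, lowers the electron density of the pyrimidine (which guards its C5 against later bromination) and screens both ring nitrogens from metals.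

Step 2
Reactants: 2 di-tert-butyl (4-chloropyrimidin-2-yl)imidodicarbonate; 3 tributyl(1-ethoxyvinyl)stannane
Product: 5 di-tert-butyl [4-(bromoacetyl)pyrimidin-2-yl]imidodicarbonate, via 1-ethoxyvinylpyrimidine 4 (not isolated)
Conditions: PdCl2(PPh3)2 (5 mol %), 1,4-dioxane, 90 °C; then 0 °C, H2O, NBS (1.05 equiv)
Reagents that add atoms: N-bromosuccinimide, O=C1CCC(=O)N1Br; water, O
Why: Stille coupling occurs readily at the activated C4–Cl bond of a pyrimidine, and the electron-rich enol ether 4 is then the only site that NBS attacks, the bromo-oxocarbenium ion being captured by water and collapsing with loss of ethanol to the α-bromo ketone.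

Step 3
Reactants: 5 di-tert-butyl [4-(bromoacetyl)pyrimidin-2-yl]imidodicarbonate; 6 p-toluenesulfonamide
Product: 7 N-[2-{2-[bis(tert-butoxycarbonyl)amino]pyrimidin-4-yl}-2-oxoethyl]-4-methylbenzenesulfonamide
Conditions: 6 (3 equiv), K2CO3 (1.2 equiv), MeCN, 0 °C → rt
Reagents that add atoms: none
Why: SN2 N-alkylation of the sulfonamide anion by a very reactive α-bromo ketone that has no α′-hydrogen, with the sulfonamide in excess to suppress a second alkylation.

Step 4
Reactants: 7 N-[2-{2-[bis(tert-butoxycarbonyl)amino]pyrimidin-4-yl}-2-oxoethyl]-4-methylbenzenesulfonamide; 8 ethynylmagnesium bromide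
Product: 9 (±)-N-[2-{2-[bis(tert-butoxycarbonyl)amino]pyrimidin-4-yl}-2-hydroxybut-3-yn-1-yl]-4-methylbenzenesulfonamide
Conditions: 8 (3 equiv, THF solution), LaCl3·2LiCl (30 mol %), THF, −40 → 0 °C; aq NH4Cl
Reagents that add atoms: none
Why: Grignard 1,2-addition (alkynylation) to a strongly electrophilic heteroaryl ketone, in which the first equivalent removes the sulfonamide proton and thereby disfavours enolization, the lanthanum salt favours carbonyl addition over attack at Boc or at the ring, and the new quaternary carbinol centre forms without facial control as a racemate, which is irrelevant because it is erased in step 10.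

Step 5
Reactants: 9 (±)-N-[2-{2-[bis(tert-butoxycarbonyl)amino]pyrimidin-4-yl}-2-hydroxybut-3-yn-1-yl]-4-methylbenzenesulfonamide
Product: 10 (±)-N-[2-{2-[bis(tert-butoxycarbonyl)amino]pyrimidin-4-yl}-2-(triethylsilyloxy)but-3-yn-1-yl]-4-methylbenzenesulfonamide
Conditions: Et3SiCl (1.5 equiv), imidazole (3 equiv), DMAP (10 mol %), DMF, rt
Reagents that add atoms: chlorotriethylsilane, CC[Si](Cl)(CC)CC
Why: Imidazole-promoted O-silylation is selective for the alcohol (any N-silyl sulfonamide hydrolyses on work-up) and masks a hydroxyl group that would otherwise add to the neighbouring ynamide under base.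

Step 6
Reactants: 10 (±)-N-[2-{2-[bis(tert-butoxycarbonyl)amino]pyrimidin-4-yl}-2-(triethylsilyloxy)but-3-yn-1-yl]-4-methylbenzenesulfonamide; 11 phenyl[(trimethylsilyl)ethynyl]iodonium trifluoromethanesulfonate
Product: 13 (±)-N-ethynyl-N-[2-{2-[bis(tert-butoxycarbonyl)amino]pyrimidin-4-yl}-2-(triethylsilyloxy)but-3-yn-1-yl]-4-methylbenzenesulfonamide, via C-silylated ynamide 12 (not isolated)
Conditions: KN(SiMe3)2 (1.05 equiv), toluene, 0 °C; 11 (1.2 equiv), 0 °C → rt; then MeOH, K2CO3 (20 mol %), 0 °C, brief
Reagents that add atoms: none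
Why: N-alkynylation with an alkynyl(aryl)iodonium salt, in which the sulfonamide anion adds to the β-carbon, iodobenzene leaves and the alkylidene carbene rearranges by a fast 1,2-silyl shift (the quaternary carbon offers no C–H for 1,5-insertion), after which carbonate-catalysed methanolysis removes the labile C(sp)–SiMe3 group but not the tertiary triethylsilyl ether.

Step 7
Reactants: 13 (±)-N-ethynyl-N-[2-{2-[bis(tert-butoxycarbonyl)amino]pyrimidin-4-yl}-2-(triethylsilyloxy)but-3-yn-1-yl]-4-methylbenzenesulfonamide; 14 bis(trimethylsilyl)acetylene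
Product: 15 (±)-3-{2-[bis(tert-butoxycarbonyl)amino]pyrimidin-4-yl}-1-tosyl-3-(triethylsilyloxy)-5,6-bis(trimethylsilyl)indoline
Conditions: CpCo(CO)2 (20 mol %), 14 (20 equiv), toluene, reflux, visible-light lamp, Ar; 13 and CpCo(CO)2 added together by syringe pump over 8 h
Reagents that add atoms: none
Why: Heat and light strip CO from CpCo(CO)2 to give a monovalent CpCo fragment that binds both tethered alkynes of 13 and couples them oxidatively to a trivalent cobaltacyclopentadiene, creating C3a–C7a, after which uptake of 14 and reductive elimination create C4–C5 and C6–C7 and return the monovalent metal. The closest known reactions are the CpCo(CO)2 cotrimerization of hepta-1,6-diynes with bis(trimethylsilyl)acetylene to 5,6-disilylindanes and the metal-catalysed [2+2+2] cyclization of nitrogen-tethered ynamide diynes to indolines. The five-membered nitrogen ring closes in the intramolecular oxidative coupling, as the ring fused to the metallacycle across the three-atom N1–C2–C3 tether, and the benzene ring closes when the third alkyne is incorporated and the metal is expelled. No stereocentre is formed, and the existing quaternary C3 is untouched and stays racemic. The step needs cross- over self-trimerization, which is secured because 14 is too hindered to trimerize and is present in large excess, 13 is kept dilute by slow addition, geminal substitution at C3 favours the intramolecular coupling, and the symmetry of 14 excludes regioisomers. The quaternary C3 rules out propargyl–allene drift, and the two Boc groups screen the pyrimidine nitrogens from cobalt.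

Step 8
Reactants: 15 (±)-3-{2-[bis(tert-butoxycarbonyl)amino]pyrimidin-4-yl}-1-tosyl-3-(triethylsilyloxy)-5,6-bis(trimethylsilyl)indoline
Product: 16 (±)-5,6-dibromo-3-{2-[bis(tert-butoxycarbonyl)amino]pyrimidin-4-yl}-1-tosyl-3-(triethylsilyloxy)indoline
Conditions: Br2 (2.5 equiv), pyridine (3 equiv), CH2Cl2, 0 °C → rt, dark; aq Na2S2O3
Reagents that add atoms: bromine, BrBr
Why: Electrophilic aromatic ipso-substitution (bromodesilylation), in which attack at each silicon-bearing carbon gives a β-silyl-stabilised arenium ion that loses the silyl group faster than any C–H site reacts, the first exchange (C5, para to N1) being helped by relief of strain between the ortho silyl groups, while pyridine ties up Me3SiBr so that Boc and silyl ether survive and the doubly acylated aminopyrimidine stays inert.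

Step 9
Reactants: 16 (±)-5,6-dibromo-3-{2-[bis(tert-butoxycarbonyl)amino]pyrimidin-4-yl}-1-tosyl-3-(triethylsilyloxy)indoline
Product: 17 (±)-5,6-dibromo-3-{2-[bis(tert-butoxycarbonyl)amino]pyrimidin-4-yl}-1-tosylindolin-3-ol
Conditions: HF·pyridine, pyridine/THF, 0 °C → rt (plastic vessel)
Reagents that add atoms: none
Why: Fluoride-driven Si–O cleavage under buffered, weakly acidic conditions leaves Boc, tosyl and aryl bromides untouched and avoids a free alkoxide.

Step 10
Reactants: 17 (±)-5,6-dibromo-3-{2-[bis(tert-butoxycarbonyl)amino]pyrimidin-4-yl}-1-tosylindolin-3-ol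
Product: 18 di-tert-butyl [4-(5,6-dibromo-1-tosyl-1H-indol-3-yl)pyrimidin-2-yl]imidodicarbonate
Conditions: SOCl2 (2 equiv), pyridine, CH2Cl2, 0 °C → rt
Reagents that add atoms: none
Why: Dehydration of a tertiary alcohol by O-sulfinylation and pyridine-induced E2 loss of a C2 hydrogen (the only β-hydrogens present) is driven by formation of the aromatic indole and does not depend on a C3 cation, which the pyrimidine would destabilise, and the stereocentre disappears here.

Step 11
Reactants: 18 di-tert-butyl [4-(5,6-dibromo-1-tosyl-1H-indol-3-yl)pyrimidin-2-yl]imidodicarbonate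
Product: 20 meridianin F [4-(5,6-dibromo-1H-indol-3-yl)pyrimidin-2-amine], via N-tosylmeridianin F 19 (not isolated)
Conditions: TFA, CH2Cl2, rt; evaporate; then NaOH (2 M aq), MeOH/THF, 60 °C
Reagents that add atoms: none
Why: Acidolysis of both tert-butyl carbamates (loss of isobutene and CO2) followed by hydroxide attack at sulfur of the N-sulfonylindole, whose electron-poor indolide is a good leaving group, are standard deprotections that touch neither the C–Br bonds nor the aminopyrimidine.

Compound list
1 | 2-amino-4-chloropyrimidine | Nc1nccc(Cl)n1 | starting material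
2 | di-tert-butyl (4-chloropyrimidin-2-yl)imidodicarbonate | CC(C)(C)OC(=O)N(C(=O)OC(C)(C)C)c1nccc(Cl)n1 | intermediate
3 | tributyl(1-ethoxyvinyl)stannane | C=C(OCC)[Sn](CCCC)(CCCC)CCCC | starting material
4 | di-tert-butyl [4-(1-ethoxyvinyl)pyrimidin-2-yl]imidodicarbonate (not isolated) | C=C(OCC)c1ccnc(N(C(=O)OC(C)(C)C)C(=O)OC(C)(C)C)n1 | intermediate
5 | di-tert-butyl [4-(bromoacetyl)pyrimidin-2-yl]imidodicarbonate | O=C(CBr)c1ccnc(N(C(=O)OC(C)(C)C)C(=O)OC(C)(C)C)n1 | intermediate
6 | p-toluenesulfonamide | Cc1ccc(S(N)(=O)=O)cc1 | starting material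
7 | N-[2-{2-[bis(tert-butoxycarbonyl)amino]pyrimidin-4-yl}-2-oxoethyl]-4-methylbenzenesulfonamide | Cc1ccc(cc1)S(=O)(=O)NCC(=O)c1ccnc(N(C(=O)OC(C)(C)C)C(=O)OC(C)(C)C)n1 | intermediate
8 | ethynylmagnesium bromide | C#C[Mg]Br | starting material
9 | (±)-N-[2-{2-[bis(tert-butoxycarbonyl)amino]pyrimidin-4-yl}-2-hydroxybut-3-yn-1-yl]-4-methylbenzenesulfonamide | Cc1ccc(cc1)S(=O)(=O)NCC(O)(C#C)c1ccnc(N(C(=O)OC(C)(C)C)C(=O)OC(C)(C)C)n1 | intermediate
10 | (±)-N-[2-{2-[bis(tert-butoxycarbonyl)amino]pyrimidin-4-yl}-2-(triethylsilyloxy)but-3-yn-1-yl]-4-methylbenzenesulfonamide | CC[Si](CC)(CC)OC(CNS(=O)(=O)c1ccc(C)cc1)(C#C)c1ccnc(N(C(=O)OC(C)(C)C)C(=O)OC(C)(C)C)n1 | intermediate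
11 | phenyl[(trimethylsilyl)ethynyl]iodonium trifluoromethanesulfonate | C[Si](C)(C)C#C[I+]c1ccccc1.[O-]S(=O)(=O)C(F)(F)F | starting material
12 | (±)-N-[(trimethylsilyl)ethynyl]-N-[2-{2-[bis(tert-butoxycarbonyl)amino]pyrimidin-4-yl}-2-(triethylsilyloxy)but-3-yn-1-yl]-4-methylbenzenesulfonamide (not isolated) | CC[Si](CC)(CC)OC(CN(C#C[Si](C)(C)C)S(=O)(=O)c1ccc(C)cc1)(C#C)c1ccnc(N(C(=O)OC(C)(C)C)C(=O)OC(C)(C)C)n1 | intermediate
13 | (±)-N-ethynyl-N-[2-{2-[bis(tert-butoxycarbonyl)amino]pyrimidin-4-yl}-2-(triethylsilyloxy)but-3-yn-1-yl]-4-methylbenzenesulfonamide | C#CN(CC(C#C)(O[Si](CC)(CC)CC)c1ccnc(N(C(=O)OC(C)(C)C)C(=O)OC(C)(C)C)n1)S(=O)(=O)c1ccc(C)cc1 | intermediate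
14 | bis(trimethylsilyl)acetylene | C[Si](C)(C)C#C[Si](C)(C)C | starting material
15 | (±)-3-{2-[bis(tert-butoxycarbonyl)amino]pyrimidin-4-yl}-1-tosyl-3-(triethylsilyloxy)-5,6-bis(trimethylsilyl)indoline | C[Si](C)(C)c1cc2c(cc1[Si](C)(C)C)N(S(=O)(=O)c1ccc(C)cc1)CC2(O[Si](CC)(CC)CC)c1ccnc(N(C(=O)OC(C)(C)C)C(=O)OC(C)(C)C)n1 | intermediate
16 | (±)-5,6-dibromo-3-{2-[bis(tert-butoxycarbonyl)amino]pyrimidin-4-yl}-1-tosyl-3-(triethylsilyloxy)indoline | Brc1cc2c(cc1Br)N(S(=O)(=O)c1ccc(C)cc1)CC2(O[Si](CC)(CC)CC)c1ccnc(N(C(=O)OC(C)(C)C)C(=O)OC(C)(C)C)n1 | intermediate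
17 | (±)-5,6-dibromo-3-{2-[bis(tert-butoxycarbonyl)amino]pyrimidin-4-yl}-1-tosylindolin-3-ol | Brc1cc2c(cc1Br)N(S(=O)(=O)c1ccc(C)cc1)CC2(O)c1ccnc(N(C(=O)OC(C)(C)C)C(=O)OC(C)(C)C)n1 | intermediate
18 | di-tert-butyl [4-(5,6-dibromo-1-tosyl-1H-indol-3-yl)pyrimidin-2-yl]imidodicarbonate | Cc1ccc(cc1)S(=O)(=O)n1cc(-c2ccnc(N(C(=O)OC(C)(C)C)C(=O)OC(C)(C)C)n2)c2cc(Br)c(Br)cc21 | intermediate
19 | 4-(5,6-dibromo-1-tosyl-1H-indol-3-yl)pyrimidin-2-amine (not isolated) | Cc1ccc(cc1)S(=O)(=O)n1cc(-c2ccnc(N)n2)c2cc(Br)c(Br)cc21 | intermediate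
20 | meridianin F, 4-(5,6-dibromo-1H-indol-3-yl)pyrimidin-2-amine | Nc1nccc(-c2c[nH]c3cc(Br)c(Br)cc23)n1 | target

Total step count: 11. Longest linear sequence: 11 steps (from 1).

Steps most likely to fail

Step 7 (key step).
- What may go wrong: self-oligomerization of the diyne could outrun capture of the cobaltacycle by the hindered silylalkyne. The pyrimidine or the ynamide could sequester cobalt. Boc could be lost thermally.
- Fallback: the benzene ring is bought instead of built. The fallback sets out from 2 and returns at 18.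
- 5,6-Dibromo-1H-indole F1 (purchased) is iodinated at C3 (I2, KOH, DMF) to 5,6-dibromo-3-iodo-1H-indole F2.
- N-Tosylation (NaH, TsCl, THF) gives 5,6-dibromo-3-iodo-1-tosyl-1H-indole F3.
- Selective iodine–magnesium exchange (i-PrMgCl·LiCl, THF, −40 °C) gives (5,6-dibromo-1-tosyl-1H-indol-3-yl)magnesium chloride F4.
- Trapping with 2-isopropoxy-4,4,5,5-tetramethyl-1,3,2-dioxaborolane gives 5,6-dibromo-3-(4,4,5,5-tetramethyl-1,3,2-dioxaborolan-2-yl)-1-tosyl-1H-indole F5.
- Suzuki–Miyaura coupling of this boronate with 2 (PdCl2(dppf), K3PO4, dioxane/water, 70 °C) should give 18, because the activated C4–Cl bond of the pyrimidine adds to zerovalent palladium faster than the aryl bromides. The route then resumes with the final deprotection.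

Step 8.
- What may go wrong: the reaction could stall after the first silicon–bromine exchange, because the remaining silyl group then sits ortho to bromine. The silyl bromide could strip Boc, which would open the pyrimidine ring to bromination. C–H bromination at C7 could compete.
- Fallback: the carbon–halogen bonds are made from boron instead of silicon. The fallback sets out from 13 and returns at 16.
- Compound 13 is cotrimerized under the cobalt conditions of the key step with 1,2-bis(4,4,5,5-tetramethyl-1,3,2-dioxaborolan-2-yl)ethyne F6 (purchased). Alkynylboronates are known partners in cobalt [2+2+2] reactions. The product is (±)-3-{2-[bis(tert-butoxycarbonyl)amino]pyrimidin-4-yl}-5,6-bis(4,4,5,5-tetramethyl-1,3,2-dioxaborolan-2-yl)-1-tosyl-3-(triethylsilyloxy)indoline F7.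
- Both C–B bonds are then exchanged by ipso-bromodeboronation (NaBr, TsN(Cl)Na, THF/water, rt). This runs near neutrality and releases no silyl halide.

Step 6.
- What may go wrong: the neopentyl-type sulfonamide anion could attack the iodonium salt so slowly that the trivalent iodine reagent decomposes first. One Boc group could be partly methanolysed during C-desilylation.
- Fallback: metal- and iodine-free addition–elimination. The fallback sets out from 10 and returns at 13.
- Compound 10 is treated with NaH and (Z)-1,2-dichloroethene in DMF (rt → 50 °C).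
- The base generates chloroethyne F8 in the flask, and the sulfonamide anion adds to it in anti fashion. This gives the (±)-(Z)-N-(2-chlorovinyl) derivative of 10 F9.
- A second anti dehydrochlorination by excess NaH delivers the terminal ynamide 13 directly, without a carbene, a C-silyl group or methanol.
- The absence of an acidic propargylic C–H in 10 is what allows this strongly basic alternative.

Further compounds
F1 | step 7 | 5,6-dibromo-1H-indole (purchased) | Brc1cc2cc[nH]c2cc1Br
F2 | step 7 | 5,6-dibromo-3-iodo-1H-indole | Ic1c[nH]c2cc(Br)c(Br)cc12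
F3 | step 7 | 5,6-dibromo-3-iodo-1-tosyl-1H-indole | Cc1ccc(cc1)S(=O)(=O)n1cc(I)c2cc(Br)c(Br)cc21
F4 | step 7 | (5,6-dibromo-1-tosyl-1H-indol-3-yl)magnesium chloride | Cc1ccc(cc1)S(=O)(=O)n1cc([Mg]Cl)c2cc(Br)c(Br)cc21
F5 | step 7 | 5,6-dibromo-3-(4,4,5,5-tetramethyl-1,3,2-dioxaborolan-2-yl)-1-tosyl-1H-indole | Cc1ccc(cc1)S(=O)(=O)n1cc(B2OC(C)(C)C(C)(C)O2)c2cc(Br)c(Br)cc21
F6 | step 8 | 1,2-bis(4,4,5,5-tetramethyl-1,3,2-dioxaborolan-2-yl)ethyne (purchased) | CC1(C)OB(C#CB2OC(C)(C)C(C)(C)O2)OC1(C)C
F7 | step 8 | (±)-3-{2-[bis(tert-butoxycarbonyl)amino]pyrimidin-4-yl}-5,6-bis(4,4,5,5-tetramethyl-1,3,2-dioxaborolan-2-yl)-1-tosyl-3-(triethylsilyloxy)indoline | CC1(C)OB(OC1(C)C)c1cc2c(cc1B1OC(C)(C)C(C)(C)O1)N(S(=O)(=O)c1ccc(C)cc1)CC2(O[Si](CC)(CC)CC)c1ccnc(N(C(=O)OC(C)(C)C)C(=O)OC(C)(C)C)n1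
F8 | step 6 | chloroethyne (formed in the flask) | C#CCl
F9 | step 6 | (±)-(Z)-N-(2-chlorovinyl)-N-[2-{2-[bis(tert-butoxycarbonyl)amino]pyrimidin-4-yl}-2-(triethylsilyloxy)but-3-yn-1-yl]-4-methylbenzenesulfonamide | Cl/C=C\N(CC(C#C)(O[Si](CC)(CC)CC)c1ccnc(N(C(=O)OC(C)(C)C)C(=O)OC(C)(C)C)n1)S(=O)(=O)c1ccc(C)cc1
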